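**Strategy.** Ring A (C1–C5, C10) is disconnected across C1–C10 and C4–C5. The cis ring fusion (5-H and 10-CH3 on one face), the C6/C9 oxygenation pattern of ring B and the C2 oxygen flanked by two CH2 groups identify ring B as 2,6-dimethyl-1,4-benzoquinone and ring A as a 2-silyloxydiene. One catalytic enantioselective endo Diels–Alder reaction closes ring A and sets C4, C5 and C10. Its precursor is a (Z)-configured 4,4-disubstituted 2-(triisopropylsilyloxy)diene made from a propargyl ether. The residual enedione then delivers the C6 alcohol and, through an enol triflate, the C8=C9 alkene and the side chain, whose butenolide is introduced preformed.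

Key step: step 5

Remark: labdane numbering is used (ring A = C1, C2, C3, C4, C5, C10; ring B = C5 to C10; C19 = CH2O on C4; side chain C11–C16); β is the face of the C10 methyl. The SMILES is read as the cis-fused decalin (2R,4S,5S,6S,10S): 5β-H, 4β-CH2OAc, 4α-CH3, 2α-OH, 6α-OH. TBS = tert-butyldimethylsilyl, TIPS = triisopropylsilyl, TES = triethylsilyl, Tf = SO2CF3.

Step 1
Reactants: 1 tert-butyldimethyl(prop-2-yn-1-yloxy)silane; 2 N-methoxy-N-methylcarbamoyl chloride
Product: 4 4-(tert-butyldimethylsilyloxy)-N-methoxy-N-methylbut-2-ynamide, via lithium acetylide 3 (not isolated)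
Conditions: n-BuLi, THF, −78 °C; then 2, −78 → 0 °C
Reagents that add atoms: none
Why: Acylation of a lithium acetylide with a carbamoyl chloride gives the alkynyl Weinreb amide, which does not add a second acetylide.

Step 2
Reactants: 4 4-(tert-butyldimethylsilyloxy)-N-methoxy-N-methylbut-2-ynamide
Product: 5 (Z)-4-(tert-butyldimethylsilyloxy)-N-methoxy-N,3-dimethylbut-2-enamide
Conditions: Me2CuLi (from MeLi and CuI), THF, −78 °C; MeOH quench at −78 °C, then aq. NH4Cl
Reagents that add atoms: lithium dimethylcuprate, [Li+].C[Cu-]C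
Why: syn-Carbocupration (conjugate addition of a Gilman cuprate to the ynamide) puts CH3 and copper cis, so protonation with retention at low temperature should leave CH2OTBS cis to the carbonyl, the (Z)-alkene.

Step 3
Reactants: 5 (Z)-4-(tert-butyldimethylsilyloxy)-N-methoxy-N,3-dimethylbut-2-enamide
Product: 6 (Z)-5-(tert-butyldimethylsilyloxy)-4-methylpent-3-en-2-one
Conditions: MeMgBr, THF, 0 °C; aq. NH4Cl
Reagents that add atoms: methylmagnesium bromide, C[Mg]Br
Why: Weinreb ketone synthesis: the magnesium chelate stops at the ketone stage, and the β,β-disubstituted (Z)-alkene is neither attacked nor isomerised.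

Step 4
Reactants: 6 (Z)-5-(tert-butyldimethylsilyloxy)-4-methylpent-3-en-2-one
Product: 8 (Z)-5-(tert-butyldimethylsilyloxy)-4-methyl-2-(triisopropylsilyloxy)penta-1,3-diene, via lithium dienolate 7 (not isolated)
Conditions: LiN(i-Pr)2, THF, −78 °C; then TIPSOTf, −78 → 0 °C
Reagents that add atoms: triisopropylsilyl triflate, CC(C)[Si](C(C)C)(C(C)C)OS(=O)(=O)C(F)(F)F
Why: Kinetic deprotonation of the methyl ketone at the methyl group and O-silylation (silyl enol ether formation) give the cross-conjugated 2-silyloxydiene with the alkene geometry unchanged.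

Step 5
Reactants: 8 (Z)-5-(tert-butyldimethylsilyloxy)-4-methyl-2-(triisopropylsilyloxy)penta-1,3-diene; 9 2,6-dimethyl-1,4-benzoquinone
Product: 10 cis-fused enedione adduct (5β-H, 10β-CH3, 4α-CH3, 4β-CH2OTBS; TIPS enol ether at C2=C3; C6=O, C7=C8, C9=O)
Conditions: (R)-B-(o-tolyl)-3,3-diphenylpyrrolo-oxazaborolidine (C24H24BNO, 20 mol %), HN(SO2CF3)2 (20 mol %), CH2Cl2, −78 → −40 °C
Reagents that add atoms: none
Why: The protonated oxazaborolidine binds the C6 carbonyl of 9 (the more basic, unhindered one, flanked by two C–H), so the diene adds by an asynchronous endo [4+2] cycloaddition in which the silyloxy-activated terminus C1 bonds first to the methyl-bearing β-carbon C10 and C4 then bonds to C5. The closest known reaction type is the oxazaborolidinium-catalysed enantioselective Diels–Alder reaction of 2-(triisopropylsilyloxy)butadienes with methyl-substituted 1,4-benzoquinones. Ring A closes as a six-membered ring by suprafacial [4+2] cycloaddition (in the limit of full asynchronicity, Mukaiyama–Michael addition followed by 6-endo-trig closure), which can only give the cis fusion. C5 and C10 are set relative to each other by the suprafacial addition and in the absolute sense by the catalyst, which shields one face of the bound quinone C=C (sense assigned from the accepted C–H···O binding model, the antipodal catalyst being equally available); C4 follows from the (Z)-geometry of 8 and the endo mode, which put the inside CH2OTBS group cis to H5 and the C10 methyl and the outside CH3 cis to C6. The step needs regioselectivity (C1 to C10; secured by the C2 silyloxy group, by activation through C6=O and by the fact that the other orientation would join two quaternary carbons), endo selectivity (secondary overlap with the enedione, and the inside substituent clashes with ring B in the exo mode) and retention of diene geometry (ring closure faster than C3–C4 rotation).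

Step 6
Reactants: 10 cis-fused enedione adduct
Product: 11 6α-allylic alcohol (C9 enone and TIPS enol ether retained)
Conditions: NaBH4, CeCl3·7H2O, MeOH/CH2Cl2, −78 °C (10 used without delay)
Reagents that add atoms: none
Why: Luche 1,2-reduction takes the less hindered C6 carbonyl (C9 is flanked by quaternary C10 and the C8 methyl) from the convex β face, anti to the C4 quaternary carbon on the α side (Felkin–Anh), which gives the 6α-alcohol and removes the epimerisable C5–H/C6=O pair.

Step 7
Reactants: 11 6α-allylic alcohol
Product: 12 6α-triethylsilyl ether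
Conditions: TESOTf, 2,6-lutidine, CH2Cl2, −78 °C
Reagents that add atoms: triethylsilyl triflate, CC[Si](CC)(CC)OS(=O)(=O)C(F)(F)F
Why: Silyl ether formation with a silyl triflate protects the hindered alcohol without touching the enol ether, so that no alkoxide is present in the triflation.

Step 8
Reactants: 12 6α-triethylsilyl ether
Product: 15 keto diol enol triflate (C2 ketone; 6α-OH; C19-OH; C8=C9 with C9-OTf), via lithium enolate 13 (not isolated), via silylated enol triflate 14 (not isolated)
Conditions: LiBH(s-Bu)3, THF, −78 °C; N-(5-chloropyridin-2-yl)bis(trifluoromethanesulfonyl)imide, −78 → 0 °C; then HF·pyridine, THF, 0 → 23 °C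
Reagents that add atoms: N-(5-chloropyridin-2-yl)bis(trifluoromethanesulfonyl)imide, FC(F)(F)S(=O)(=O)N(c1ccc(Cl)cn1)S(=O)(=O)C(F)(F)F
Why: Reductive triflation: conjugate hydride addition to the unsubstituted C7 of the α-methyl enone gives the C9 enolate regiospecifically, O-triflation fixes the C8=C9 alkene, and HF then cleaves the TES ether, the primary TBS ether and the silyl enol ether (C2 ketone).

Step 9
Reactants: 15 keto diol enol triflate
Product: 16 C19 acetate (C2 ketone, 6α-OH, C9-OTf)
Conditions: AcCl, 2,4,6-collidine, CH2Cl2, −78 °C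
Reagents that add atoms: acetyl chloride, CC(Cl)=O
Why: Chemoselective acylation: acetyl chloride with a hindered pyridine base at low temperature should acetylate the primary C19 hydroxyl much faster than the secondary C6 hydroxyl next to the C4 quaternary centre.

Step 10
Reactants: 16 C19 acetate
Product: 17 2α,6α-diol (19-OAc, C9-OTf)
Conditions: LiBH(s-Bu)3 (2.2 equiv), THF, −78 °C; AcOH quench at −78 °C
Reagents that add atoms: none
Why: Ketone reduction under steric approach control: in the favoured chair of ring A the 4α-CH3 and C9 are syn-axial on the α face of C2 (the other chair has syn-diaxial CH2OAc/CH3 and 6-OH/C1 contacts), so the bulky hydride should enter equatorially from the β face and give the 2α-alcohol.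

Step 11
Reactants: 17 2α,6α-diol enol triflate
Product: 18 9-vinyl diene (C8=C9–C11=C12; 2α,6α-diol; 19-OAc)
Conditions: tributyl(vinyl)stannane, Pd(PPh3)4 (10 mol %), LiCl, THF, 65 °C
Reagents that add atoms: tributyl(vinyl)stannane, C=C[Sn](CCCC)(CCCC)CCCC
Why: Stille coupling of the enol triflate installs C11–C12; congested 2,6,6-trisubstituted cyclohexenyl triflates are competent partners, and free hydroxyls and the acetate are tolerated.

Step 12
Reactants: 18 9-vinyl diene; 19 4-bromofuran-2(5H)-one
Product: 21 target CNP0201970.1, via B-alkyl-9-borabicyclononane 20 (not isolated)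
Conditions: 9-borabicyclo[3.3.1]nonane (excess), THF, 0 → 23 °C; then 19, PdCl2(dppf) [dppf = Fe(C5H4PPh2)2] (10 mol %), AsPh3, aq. K3PO4, DMF, 23 °C
Reagents that add atoms: none
Why: Anti-Markovnikov hydroboration occurs only at the terminal vinyl group (the tetrasubstituted C8=C9 is inert), and B-alkyl Suzuki–Miyaura coupling with the β-bromobutenolide joins C12 to C13 with the lactone ring already in place.

**Compound list**

1 | tert-butyldimethyl(prop-2-yn-1-yloxy)silane | C#CCO[Si](C)(C)C(C)(C)C | starting material
2 | N-methoxy-N-methylcarbamoyl chloride | CON(C)C(Cl)=O | starting material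
3 | lithium acetylide of 1 | [Li]C#CCO[Si](C)(C)C(C)(C)C | intermediate (not isolated)
4 | 4-(tert-butyldimethylsilyloxy)-N-methoxy-N-methylbut-2-ynamide | CON(C)C(=O)C#CCO[Si](C)(C)C(C)(C)C | intermediate
5 | (Z)-4-(tert-butyldimethylsilyloxy)-N-methoxy-N,3-dimethylbut-2-enamide | CON(C)C(=O)/C=C(\CO[Si](C)(C)C(C)(C)C)C | intermediate
6 | (Z)-5-(tert-butyldimethylsilyloxy)-4-methylpent-3-en-2-one | CC(=O)/C=C(\CO[Si](C)(C)C(C)(C)C)C | intermediate
7 | lithium cross-conjugated dienolate of 6 | [Li]OC(=C)/C=C(\CO[Si](C)(C)C(C)(C)C)C | intermediate (not isolated)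
8 | (Z)-5-(tert-butyldimethylsilyloxy)-4-methyl-2-(triisopropylsilyloxy)penta-1,3-diene | C=C(O[Si](C(C)C)(C(C)C)C(C)C)/C=C(\CO[Si](C)(C)C(C)(C)C)C | intermediate
9 | 2,6-dimethyl-1,4-benzoquinone | CC1=CC(=O)C=C(C)C1=O | starting material
10 | (4aR,5S,8aS)-5-[(tert-butyldimethylsilyloxy)methyl]-2,5,8a-trimethyl-7-(triisopropylsilyloxy)-4a,5,8,8a-tetrahydronaphthalene-1,4-dione (cis-fused adduct) | CC(C)(C)[Si](C)(C)OC[C@@]1(C)C=C(O[Si](C(C)C)(C(C)C)C(C)C)C[C@]2(C)C(=O)C(C)=CC(=O)[C@H]12 | intermediate
11 | 6α-alcohol of 10 (C9 enone, C7=C8, TIPS enol ether, 19-OTBS) | CC(C)(C)[Si](C)(C)OC[C@@]1(C)C=C(O[Si](C(C)C)(C(C)C)C(C)C)C[C@]2(C)C(=O)C(C)=C[C@H](O)[C@H]12 | intermediate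
12 | 6α-triethylsilyl ether of 11 | CC(C)(C)[Si](C)(C)OC[C@@]1(C)C=C(O[Si](C(C)C)(C(C)C)C(C)C)C[C@]2(C)C(=O)C(C)=C[C@H](O[Si](CC)(CC)CC)[C@H]12 | intermediate
13 | lithium C9 enolate (C8=C9, C7H2) | CC(C)(C)[Si](C)(C)OC[C@@]1(C)C=C(O[Si](C(C)C)(C(C)C)C(C)C)C[C@]2(C)C(O[Li])=C(C)C[C@H](O[Si](CC)(CC)CC)[C@H]12 | intermediate (not isolated)
14 | C9 enol triflate, fully silylated | CC(C)(C)[Si](C)(C)OC[C@@]1(C)C=C(O[Si](C(C)C)(C(C)C)C(C)C)C[C@]2(C)C(OS(=O)(=O)C(F)(F)F)=C(C)C[C@H](O[Si](CC)(CC)CC)[C@H]12 | intermediate (not isolated)
15 | C9 enol triflate with C2 ketone, 6α-OH and C19-OH | OC[C@@]1(C)CC(=O)C[C@]2(C)C(OS(=O)(=O)C(F)(F)F)=C(C)C[C@H](O)[C@H]12 | intermediate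
16 | C19 acetate of 15 | CC(=O)OC[C@@]1(C)CC(=O)C[C@]2(C)C(OS(=O)(=O)C(F)(F)F)=C(C)C[C@H](O)[C@H]12 | intermediate
17 | 2α,6α-diol, 19-acetate, C9 enol triflate | CC(=O)OC[C@@]1(C)C[C@H](O)C[C@]2(C)C(OS(=O)(=O)C(F)(F)F)=C(C)C[C@H](O)[C@H]12 | intermediate
18 | 9-vinyl diene (2α,6α-diol, 19-acetate) | CC(=O)OC[C@@]1(C)C[C@H](O)C[C@]2(C)C(C=C)=C(C)C[C@H](O)[C@H]12 | intermediate
19 | 4-bromofuran-2(5H)-one | BrC1=CC(=O)OC1 | starting material
20 | C12 B-alkyl-9-borabicyclo[3.3.1]nonane from 18 | CC(=O)OC[C@@]1(C)C[C@H](O)C[C@]2(C)C(CCB3C4CCCC3CCC4)=C(C)C[C@H](O)[C@H]12 | intermediate (not isolated)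
21 | [(1S,3R,4aS,8S,8aS)-3,8-dihydroxy-1,4a,6-trimethyl-5-[2-(5-oxo-2,5-dihydrofuran-3-yl)ethyl]-1,2,3,4,4a,7,8,8a-octahydronaphthalen-1-yl]methyl acetate (labdane numbering 2R,4S,5S,6S,10S) | CC(=O)OC[C@@]1(C)C[C@H](O)C[C@]2(C)C(CCC3=CC(=O)OC3)=C(C)C[C@H](O)[C@H]12 | target

Total steps: 12. Longest linear sequence: 12 steps (1 → 21); 9 and 19 are commercial.

**Steps most likely to fail**

Step 5. The second C–C bond may fail to follow the first, because the inside CH2OTBS group strains the s-cis diene. The reaction could then stop after Mukaiyama–Michael addition and silyl transfer, or lose fidelity at C4. Fallback: the annulation is run as two separate Michael events. Setting out from 8 and 9, the same chiral Lewis acid at −78 °C is used only for the first bond (it already fixes C10), and the silyl dienol ether (S)-6-[(Z)-5-(tert-butyldimethylsilyloxy)-4-methyl-2-oxopent-3-enyl]-2,6-dimethyl-4-(triisopropylsilyloxy)cyclohexa-2,4-dienone F1 is isolated. Ring A is then closed by an intramolecular Mukaiyama–Michael addition of its C5=C6 silyl enol ether to the (Z)-enone (catalytic HN(SO2CF3)2 or trimethylsilyl triflate, CH2Cl2, −78 °C, with O-to-O silyl transfer), through the same compact transition-state geometry as the second half of the cycloaddition. This returns to 10.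

Step 12. The alkylborane may transmetalate slowly, or the bromobutenolide may be consumed by aqueous base (hydrolysis, addition–elimination) before it couples. Fallback: a base-free cross-electrophile coupling. Setting out from 18, hydroboration with 9-borabicyclo[3.3.1]nonane (through 20) and oxidation with NaBO3·4H2O give the C12 primary alcohol F2. I2, PPh3 and imidazole (CH2Cl2, 0 °C) convert only the primary hydroxyl into the C12 iodide F3. Nickel-catalysed reductive coupling of F3 with 19 (NiI2, 4,4'-di-tert-butyl-2,2'-bipyridine, Zn, N,N-dimethylacetamide, 23 °C) comes back to the route at 21.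

Step 10. Hydride may be delivered to the wrong face if the other chair of ring A is the reacting conformer; equatorial attack would then give the axial 2β-alcohol. Fallback: thermodynamic instead of kinetic control. Setting out from 16, single-electron reduction with SmI2 (2.2 equiv), H2O and Et3N in THF at −78 °C protonates the ketyl to the more stable equatorial alcohol, which in that chair is the 2α-epimer. The route is rejoined at 17, and no compound outside the list is formed (entry F0).

**Further compounds**

F1 | step 5 | (S)-6-[(Z)-5-(tert-butyldimethylsilyloxy)-4-methyl-2-oxopent-3-enyl]-2,6-dimethyl-4-(triisopropylsilyloxy)cyclohexa-2,4-dienone | CC(C)(C)[Si](C)(C)OC/C(C)=C\C(=O)C[C@]1(C)C(=O)C(C)=CC(O[Si](C(C)C)(C(C)C)C(C)C)=C1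
F0 | step 10 | none | none
F2 | step 12 | C12 primary alcohol (9-(2-hydroxyethyl) analogue of 18) | CC(=O)OC[C@@]1(C)C[C@H](O)C[C@]2(C)C(CCO)=C(C)C[C@H](O)[C@H]12
F3 | step 12 | C12 iodide (9-(2-iodoethyl) analogue of 18) | CC(=O)OC[C@@]1(C)C[C@H](O)C[C@]2(C)C(CCI)=C(C)C[C@H](O)[C@H]12
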